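Slowness is what these runs show first: target takes days to climb and longer to fall, so I can follow the flask stage by stage.

| flask | starting material | reagent in the second phase | remark | time | volume of the second phase over the first |
|---|---|---|---|---|---|
| eta | 10 mM | 42 mM | run made earlier |  |  |
| theta | 10 mM | 66 mM | run made earlier |  |  |
| gamma | 5 mM | 30 mM | run made earlier |  |  |
| flask | 10 mM | 30.0 mM |  | 12 d | 1.0 |

- eta (time / d: target / %): 1.25: 26.2; 2.50: 34.7; 4.00: 37.4; 8.00: 30.0; 15.0: 18.2
- theta (time / d: target / %): 1.25: 33.1; 2.50: 41.1; 4.00: 40.4; 8.00: 30.8; 15.0: 17.4
- gamma (time / d: target / %): 1.25: 23.3; 2.50: 32.5; 4.00: 35.2; 8.00: 28.4; 15.0: 20.1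

(readings scatter by 1 percentage point)

- charges count per volume of the first phase; a concentration in a rate is the amount of a species over the volume of its own phase; every rate counts per litre of the first phase
- the earlier runs hold the two phases in the same ratio of volumes as the flask asked about
- a reading or a percentage of target counts all its forms, free or not

- when, up to 12 d, the flask holds most target
- the amount of target, in percent of the starting material charged, at that time

I assume that each starting material takes one reagent. For the flask that leaves 66.7 % of the reagent charge over. This is the spare share: the part of the reagent charge left unbound once the starting material is used up. In gamma the same reckoning gives 83.3 %, with the same reagent charge and half the starting material.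

In the first instants the flask and gamma draw on the same 30.0 mM of reagent, and reagent has to reach the starting material. Starting material is the limiting reagent, at 10 mM in the flask. In the middle I expect the reagent in the second phase to sag, and to sag further in the flask than in gamma. Gamma's highest reading is 35.2 % at 4.00 d. If the clock runs with the reagent level, the ratio of spare shares stretches that time to about 5.00 d. Towards the end of the earlier runs target falls, and I expect the flask's peak to stand a little under gamma's reading.

The forecast gives 4 d and 33.5 %, on the ground that “reagent depletion should matter more”. Its time is earlier than mine.

The flask gives 33.0 % at 4.82 d, so the forecast's height holds and its time is short by a factor 1.21.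

    reagent in the reaction phase ⇌ reagent in the second phase, rate k1*([reagent in the reaction phase] - [reagent in the second phase]/K1) per volume of the first phase (partition coefficient = 8.06, kL = 2.66 × 10⁻⁵ s⁻¹)
    starting material + reagent in the reaction phase ⇌ target (K = 86.0 L mol⁻¹, k = 0.00912 L mol⁻¹ s⁻¹)
    target ⇌ product in the second phase, rate k3*([target] - [product in the second phase]/K3) per volume of the first phase (partition coefficient = 12.0, kL = 2.02 × 10⁻⁵ s⁻¹)
    target → decomposed product (k = 2.19 × 10⁻⁵ s⁻¹)
    starting material → decomposition product (k = 2.19 × 10⁻⁸ s⁻¹)
    reagent in the reaction phase ⇌ dormant form (K = 0.250, k = 5.41 × 10⁻⁶ s⁻¹)

At 12.0 d the flask keeps 5.9 % of its starting material and holds 0.577 % as decomposition product, which took no reagent, so the spare reckoning leaves 68.8 % of the reagent charge unbound. Of that, 59.7 % stands in the second phase, and the gap is held as 2.20 mM reagent in the reaction phase and 0.550 mM dormant form. The neighbouring flask charges 25 mM of starting material, so its spare share is 16.7 %. At 12.0 d it keeps 17 % of its starting material and holds 0.925 % as decomposition product. The reckoning leaves 31.9 % of the reagent charge unbound, of which 28.1 % stands in the second phase, with 0.913 mM in the reaction phase and 0.230 mM dormant. Its highest target is 26.2 %.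

The data were generated by integration with constants of no real substance; the scatter is artificial.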